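**Retrosynthetic overview**
1. Target 17 is a tris(acylphloroglucinol): central ring C (butanoyl on C1, OH on C2/C4/C6) carries ring A through a CH2 on C3 and ring B through a CH2 on C5. No ring is formed in the route; ring C comes from phloroglucinol and rings A and B from 2-methylphloroglucinol.
2. Key disconnection: the C5(ring C)–CH2(ring B) bond, made last. The C3(ring C)–CH2(ring A) bond is made in the same flask just before it, so step 10 joins three building blocks (core acid 3, Mannich bases 9 and 12) around ring C in one operation.
3. Enabling feature: C3 and C5 of ring C each lie between two hydroxyl-bearing ring carbons (C2/C4 and C4/C6). Each is therefore an enol α-carbon and nucleophilic, and a CO2H on C5 is a vinylogous β-keto acid that leaves as CO2. In ring B the bridging CH2 sits on a ring carbon whose neighbour bears OH, so the CH2 can be the methylene of an o-quinone methide.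
4. The CO2H on C5 tells the two otherwise equivalent positions C3 and C5 apart: ring A is attached at C3–H first, then loss of CO2 frees C5 for ring B.
5. Rings A and B are regioisomers: in each the single OMe is para to the first acyl group put on the ring (formyl for A, which later becomes the bridging CH2; butanoyl for B).

Key step: step 10

Remark: the target has no stereocentre and no other stereogenic element, so it is one achiral compound and no stereocontrol is needed.

**Step 1**
Reactants: 1 benzene-1,3,5-triol (phloroglucinol)
Product: 2 1-(2,4,6-trihydroxyphenyl)butan-1-one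
Conditions: PrCOCl (1.0 equiv), AlCl3 (3.5 equiv), PhNO2/CH2Cl2, 0 °C to 45 °C; aq. HCl work-up
Reagents that add atoms: butanoyl chloride, CCCC(=O)Cl
Why: Friedel–Crafts C-acylation of phloroglucinol should stop at the monoketone because the chelated acyl group deactivates the ring towards a second acylation.

**Step 2**
Reactants: 2 1-(2,4,6-trihydroxyphenyl)butan-1-one
Product: 3 3-butanoyl-2,4,6-trihydroxybenzoic acid
Conditions: KHCO3 (5 equiv), H2O, CO2 (1 atm), 60 °C; then 2 M HCl, 0 °C, filtration, drying at rt
Reagents that add atoms: carbon dioxide, O=C=O, supplied by potassium hydrogencarbonate, [K+].OC([O-])=O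
Why: Kolbe–Schmitt carboxylation of a phloroglucinol, in which the ring reacts as an enolate with CO2, should carboxylate one of the two equivalent C–H positions only, because the first carboxylate deactivates the ring, and cold acidification should keep the acid from losing CO2.

**Step 3**
Reactants: 4 2-methylbenzene-1,3,5-triol (2,4,6-trihydroxytoluene)
Product: 6 2,4,6-trihydroxy-3-methylbenzaldehyde, via aryl iminium chloride 5 (not isolated)
Conditions: POCl3 (1.2 equiv), DMF (1.5 equiv), EtOAc, 0 °C to rt; then H2O, 50 °C
Reagents that add atoms: N,N-dimethylformamide, CN(C)C=O (formyl carbon); water, O (formyl oxygen)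
Why: Vilsmeier–Haack formylation should take place once at one of the two equivalent free ring positions, because the iminium group of 5 deactivates the ring until it is hydrolysed.

**Step 4**
Reactants: 6 2,4,6-trihydroxy-3-methylbenzaldehyde
Product: 7 2,6-dihydroxy-4-methoxy-3-methylbenzaldehyde
Conditions: Me2SO4 (1.0 equiv), K2CO3 (1.0 equiv), acetone, 0 °C to rt
Reagents that add atoms: dimethyl sulfate, COS(=O)(=O)OC
Why: Williamson O-methylation should take the hydroxyl para to the formyl group, which is the most acidic and the only one not tied up in a hydrogen bond to C=O.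

**Step 5**
Reactants: 7 2,6-dihydroxy-4-methoxy-3-methylbenzaldehyde
Product: 8 3-butanoyl-2,6-dihydroxy-4-methoxy-5-methylbenzaldehyde
Conditions: (PrCO)2O (1.5 equiv), BF3·OEt2 (3 equiv), 60 °C; then H2O, 50 °C
Reagents that add atoms: butanoic anhydride, CCCC(=O)OC(=O)CCC
Why: Friedel–Crafts C-acylation can only go to C5, the single unsubstituted ring carbon, because the formyl group blocks the carbon between the two hydroxyls, and BF3 should leave the aryl methyl ether intact.

**Step 6**
Reactants: 8 3-butanoyl-2,6-dihydroxy-4-methoxy-5-methylbenzaldehyde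
Product: 9 1-{3-[(dimethylamino)methyl]-2,4-dihydroxy-6-methoxy-5-methylphenyl}butan-1-one
Conditions: Me2NH (2 M in THF, 2 equiv), NaBH(OAc)3 (1.5 equiv), ClCH2CH2Cl, rt
Reagents that add atoms: dimethylamine, CNC
Why: Reductive amination should convert the formyl group into the dimethylaminomethyl group of a phenolic Mannich base, since NaBH(OAc)3 reduces the iminium ion but not the chelated aryl ketone.

**Step 7**
Reactants: 4 2-methylbenzene-1,3,5-triol
Product: 10 1-(2,4,6-trihydroxy-3-methylphenyl)butan-1-one
Conditions: PrCOCl (1.0 equiv), AlCl3 (3.5 equiv), PhNO2/CH2Cl2, 0 °C to 45 °C; aq. HCl work-up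
Reagents that add atoms: butanoyl chloride, CCCC(=O)Cl
Why: Friedel–Crafts C-acylation at one of the two equivalent free positions should stop at the monoketone because the chelated acyl group deactivates the ring.

**Step 8**
Reactants: 10 1-(2,4,6-trihydroxy-3-methylphenyl)butan-1-one
Product: 11 1-(2,6-dihydroxy-4-methoxy-3-methylphenyl)butan-1-one (aspidinol)
Conditions: Me2SO4 (1.0 equiv), K2CO3 (1.0 equiv), acetone, 0 °C to rt
Reagents that add atoms: dimethyl sulfate, COS(=O)(=O)OC
Why: Williamson O-methylation should again take the hydroxyl para to the acyl group, because the two ortho hydroxyls are hydrogen-bonded to the ketone.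

**Step 9**
Reactants: 11 1-(2,6-dihydroxy-4-methoxy-3-methylphenyl)butan-1-one
Product: 12 1-{3-[(dimethylamino)methyl]-2,6-dihydroxy-4-methoxy-5-methylphenyl}butan-1-one
Conditions: CH2(NMe2)2 (1.5 equiv), MeCN, 0 °C to rt
Reagents that add atoms: bis(dimethylamino)methane, CN(C)CN(C)C
Why: Mannich aminomethylation with the aminal, which the acidic phenol activates, can only take place at the one free ring carbon of 11.

**Step 10**
Reactants: 3 3-butanoyl-2,4,6-trihydroxybenzoic acid; 9 1-{3-[(dimethylamino)methyl]-2,4-dihydroxy-6-methoxy-5-methylphenyl}butan-1-one; 12 1-{3-[(dimethylamino)methyl]-2,6-dihydroxy-4-methoxy-5-methylphenyl}butan-1-one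
Product: 17 1-{3-[(3-butanoyl-2,6-dihydroxy-4-methoxy-5-methylphenyl)methyl]-5-[(3-butanoyl-2,4-dihydroxy-6-methoxy-5-methylphenyl)methyl]-2,4,6-trihydroxyphenyl}butan-1-one, via o-quinone methide of ring A 13 (not isolated), via dimer acid 14 (not isolated), via decarboxylated dimer 15 (not isolated), via o-quinone methide of ring B 16 (not isolated)
Conditions: (i) 3 and 9 (1:1), 1,4-dioxane, 65 °C; (ii) 12 (1.1 equiv, added slowly), AcOH (5 equiv), 100 °C; one flask
Reagents that add atoms: none
Why: In the first stage the ammonium carboxylate formed from 3 and 9 loses dimethylamine to give o-quinone methide 13, and the only C–H carbon of ring C (C3, an enol α-carbon) adds to its exocyclic methylene and rearomatises to 14. In the second stage AcOH and heat bring about ipso protonation at C5 and loss of CO2 from 14 to give 15, 12 loses dimethylamine to give o-quinone methide 16, and the freed C5 adds to the methylene of 16 to form the C5–CH2 bond and, after tautomerisation, 17 (ipso attack of 16 on C5 of 14 followed by loss of CO2 would end in the same product). The closest known reaction types are the union of acylphloroglucinols with phenolic Mannich bases through o-quinone methides to give methylene-bis(acylphloroglucinols), the thermal decarboxylation of 2,4,6-trihydroxybenzoic acids, and the use of a carboxyl group as a removable blocking group in resorcinol C-alkylation. No ring is closed and no stereocentre is formed. The step needs each arm to be attached once and to a different carbon of ring C, which is secured because 3 has a single C–H position, because its carboxyl group stays on as the carboxylate salt (which resists ipso protonation) until AcOH is added, and because 9 and 12 have no free ring position and so cannot couple with themselves. The two C–C bond formations should be the only non-reverting outcomes, since O- and N-adducts of the quinone methides revert.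

**Compound list**
1 | benzene-1,3,5-triol (phloroglucinol) | Oc1cc(O)cc(O)c1 | starting material
2 | 1-(2,4,6-trihydroxyphenyl)butan-1-one | CCCC(=O)c1c(O)cc(O)cc1O | intermediate
3 | 3-butanoyl-2,4,6-trihydroxybenzoic acid | CCCC(=O)c1c(O)cc(O)c(C(=O)O)c1O | intermediate
4 | 2-methylbenzene-1,3,5-triol (2,4,6-trihydroxytoluene) | Cc1c(O)cc(O)cc1O | starting material
5 | N-methyl-N-[(2,4,6-trihydroxy-3-methylphenyl)methylidene]methanaminium chloride | C[N+](C)=Cc1c(O)cc(O)c(C)c1O.[Cl-] | intermediate
6 | 2,4,6-trihydroxy-3-methylbenzaldehyde | O=Cc1c(O)cc(O)c(C)c1O | intermediate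
7 | 2,6-dihydroxy-4-methoxy-3-methylbenzaldehyde | O=Cc1c(O)cc(OC)c(C)c1O | intermediate
8 | 3-butanoyl-2,6-dihydroxy-4-methoxy-5-methylbenzaldehyde | O=Cc1c(O)c(C(=O)CCC)c(OC)c(C)c1O | intermediate
9 | 1-{3-[(dimethylamino)methyl]-2,4-dihydroxy-6-methoxy-5-methylphenyl}butan-1-one | CCCC(=O)c1c(O)c(CN(C)C)c(O)c(C)c1OC | intermediate
10 | 1-(2,4,6-trihydroxy-3-methylphenyl)butan-1-one | CCCC(=O)c1c(O)cc(O)c(C)c1O | intermediate
11 | 1-(2,6-dihydroxy-4-methoxy-3-methylphenyl)butan-1-one (aspidinol) | CCCC(=O)c1c(O)cc(OC)c(C)c1O | intermediate
12 | 1-{3-[(dimethylamino)methyl]-2,6-dihydroxy-4-methoxy-5-methylphenyl}butan-1-one | CCCC(=O)c1c(O)c(CN(C)C)c(OC)c(C)c1O | intermediate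
13 | 2-butanoyl-5-hydroxy-3-methoxy-4-methyl-6-methylidenecyclohexa-2,4-dien-1-one | C=C1C(=O)C(C(=O)CCC)=C(OC)C(C)=C1O | intermediate
14 | 3-butanoyl-5-[(3-butanoyl-2,6-dihydroxy-4-methoxy-5-methylphenyl)methyl]-2,4,6-trihydroxybenzoic acid | CCCC(=O)c1c(O)c(Cc2c(O)c(C)c(OC)c(C(=O)CCC)c2O)c(O)c(C(=O)O)c1O | intermediate
15 | 1-{3-[(3-butanoyl-2,6-dihydroxy-4-methoxy-5-methylphenyl)methyl]-2,4,6-trihydroxyphenyl}butan-1-one | CCCC(=O)c1c(O)c(Cc2c(O)c(C)c(OC)c(C(=O)CCC)c2O)c(O)cc1O | intermediate
16 | 2-butanoyl-3-hydroxy-5-methoxy-4-methyl-6-methylidenecyclohexa-2,4-dien-1-one | C=C1C(=O)C(C(=O)CCC)=C(O)C(C)=C1OC | intermediate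
17 | 1-{3-[(3-butanoyl-2,6-dihydroxy-4-methoxy-5-methylphenyl)methyl]-5-[(3-butanoyl-2,4-dihydroxy-6-methoxy-5-methylphenyl)methyl]-2,4,6-trihydroxyphenyl}butan-1-one | CCCC(=O)c1c(O)c(Cc2c(O)c(C)c(OC)c(C(=O)CCC)c2O)c(O)c(Cc2c(O)c(C(=O)CCC)c(O)c(C)c2OC)c1O | target

**Totals**
Total step count: 10. Longest linear sequence: 5 steps (steps 3, 4, 5, 6 and 10).

**Steps most likely to fail**

1. Step 10. The carboxyl group of 3 may be lost already in the first stage, by ipso protonation or ipso attack. That would free both central positions too early and let the same arm go on twice. Fallback: a sturdier gate and separate operations, setting out from 3. The carboxylate of 3 is benzylated (BnBr, KHCO3, DMF, rt) to give benzyl 3-butanoyl-2,4,6-trihydroxybenzoate F1, which cannot lose CO2. F1 is heated with 9 (dioxane, 90 °C) to give benzyl 3-butanoyl-5-[(3-butanoyl-2,6-dihydroxy-4-methoxy-5-methylphenyl)methyl]-2,4,6-trihydroxybenzoate F2. Hydrogenolysis of F2 (H2, Pd/C, EtOAc, rt) gives 14, where the fallback comes back to the route. 14 is then heated with 12 and AcOH as in the second stage of step 10 to give 17.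

2. Step 2. The carboxylation equilibrium may not be driven to the acid, or CO2 may be lost again during acidification and drying. Fallback: no gate at all and two separate, known Mannich-base couplings, setting out from 2 and 9. A three-fold excess of 2 is heated with 9 (dioxane, 90 °C), so that attachment of ring A stops after one position. 15 is isolated and the excess 2 recovered. The fallback comes back to the route at 15, which is heated with 12 (AcOH, dioxane, 100 °C) to give 17. It makes no compound outside the compound list.

3. Step 5. Acylation of the formyl-deactivated ring may stop at O-acylation, or the formyl group may be lost by acid-promoted deformylation. Fallback: the methyl ether of ring A is placed with protecting groups instead of a formyl group, setting out from 10. Two-fold benzylation (BnBr 2.1 equiv, K2CO3, DMF, rt) should take the para hydroxyl and the less hindered ortho hydroxyl and leave the chelated hydroxyl next to the C-methyl group, giving 1-[4,6-bis(benzyloxy)-2-hydroxy-3-methylphenyl]butan-1-one F3. Methylation of that hydroxyl (MeI, K2CO3, DMF, 50 °C) gives 1-[4,6-bis(benzyloxy)-2-methoxy-3-methylphenyl]butan-1-one F4. Hydrogenolysis (H2, Pd/C, EtOAc, rt) gives 1-(4,6-dihydroxy-2-methoxy-3-methylphenyl)butan-1-one F5. Mannich aminomethylation of F5 at its one free ring carbon (CH2(NMe2)2, MeCN, 0 °C to rt) comes back to the route at 9.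

**Further compounds**
F1 | step 10 | benzyl 3-butanoyl-2,4,6-trihydroxybenzoate | CCCC(=O)c1c(O)cc(O)c(C(=O)OCc2ccccc2)c1O
F2 | step 10 | benzyl 3-butanoyl-5-[(3-butanoyl-2,6-dihydroxy-4-methoxy-5-methylphenyl)methyl]-2,4,6-trihydroxybenzoate | CCCC(=O)c1c(O)c(Cc2c(O)c(C)c(OC)c(C(=O)CCC)c2O)c(O)c(C(=O)OCc2ccccc2)c1O
F0 | step 2 | none | none
F3 | step 5 | 1-[4,6-bis(benzyloxy)-2-hydroxy-3-methylphenyl]butan-1-one | CCCC(=O)c1c(O)c(C)c(OCc2ccccc2)cc1OCc1ccccc1
F4 | step 5 | 1-[4,6-bis(benzyloxy)-2-methoxy-3-methylphenyl]butan-1-one | CCCC(=O)c1c(OC)c(C)c(OCc2ccccc2)cc1OCc1ccccc1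
F5 | step 5 | 1-(4,6-dihydroxy-2-methoxy-3-methylphenyl)butan-1-one | CCCC(=O)c1c(OC)c(C)c(O)cc1O
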